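**Retrosynthetic overview**
1. Target 14 ⇐ ester–imide 12: the free acid is unmasked last by hydroperoxide cleavage of an N-acyl oxazolidinone; the methyl ester is carried through intact.
2. Key disconnection, the bond between the ester α-carbon and the central three-carbon chain: radical, enantioconvergent nickel hydride hydroalkylation of terminal olefin 5 with racemic α-bromo ester 11. It joins the two halves and sets the (R) ester centre by catalyst control.
3. Olefin 5 ⇐ three-component radical addition/allyl transfer: 2-(furan-3-yl)ethyl radical (from iodide 2) + acrylimide 4 + allylstannane; the auxiliary sets the acid-bearing centre.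
4. Bromo ester 11 ⇐ methyl acetoacetate 6 + homoprenyl bromide 7 (alkylation, then bromination/deacetylation).
5. Rings: none is built; the furan is bought intact and the oxazolidinone is a removable auxiliary.

The ligand enantiomer that gives the (R) ester centre in step 6 is to be identified on a model olefin.

**Step 1**
Reactants: 1 2-(furan-3-yl)ethan-1-ol
Product: 2 3-(2-iodoethyl)furan
Conditions: PPh3 (1.2 equiv), I2 (1.2 equiv), imidazole (1.5 equiv), CH2Cl2, 0 °C → rt, dark
Reagents that add atoms: iodine, II
Why: Appel-type iodination (SN2 displacement of the alkoxyphosphonium by iodide) of a primary alcohol under neutral conditions that leave the furan untouched.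

**Step 2**
Reactants: 3 acryloyl chloride
Product: 4 (S)-3-acryloyl-4-(diphenylmethyl)oxazolidin-2-one
Conditions: (S)-4-(diphenylmethyl)oxazolidin-2-one, MeMgBr (1.05 equiv), THF, 0 °C; then 3 (1.2 equiv), −78 → 0 °C
Reagents that add atoms: (S)-4-(diphenylmethyl)oxazolidin-2-one, O=C1N[C@@H](C(c2ccccc2)c2ccccc2)CO1
Why: N-acylation of the bromomagnesium oxazolidinide (Evans acylation), which avoids the acrylate polymerisation seen with lithium bases; the auxiliary stereocentre is not touched.

**Step 3**
Reactants: 4 (S)-3-acryloyl-4-(diphenylmethyl)oxazolidin-2-one; 2 3-(2-iodoethyl)furan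
Product: 5 (S)-4-(diphenylmethyl)-3-[(R)-2-[3-(furan-3-yl)propyl]pent-4-enoyl]oxazolidin-2-one
Conditions: 2 (3 equiv), allylSnBu3 (3 equiv), MgBr2·OEt2 (2 equiv), (Bu3Sn)2 (10 mol %), hν (sun lamp), CH2Cl2, −78 °C
Reagents that add atoms: allyltributylstannane, C=CC[Sn](CCCC)(CCCC)CCCC
Why: Lewis-acid-promoted three-component radical conjugate addition/allyl transfer (Keck-type allylation in a stannyl radical chain): the primary 2-(furan-3-yl)ethyl radical adds to the MgBr2-chelated acrylimide and the resulting s-cis α-acyl radical is allylated on the face anti to the CHPh2 group, which sets the future acid-bearing centre with the same sense as an Evans enolate allylation.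

**Step 4**
Reactants: 6 methyl acetoacetate; 7 5-bromo-2-methylpent-2-ene
Product: 8 methyl 2-acetyl-6-methylhept-5-enoate (racemic)
Conditions: 6 (1.5 equiv), K2CO3 (1.5 equiv), NaI (10 mol %), acetone, reflux
Reagents that add atoms: none
Why: Acetoacetic ester C-alkylation (iodide-assisted SN2 of the stabilised enolate on the primary bromide); excess 6 suppresses dialkylation and the product is needed only as a racemate.

**Step 5**
Reactants: 8 methyl 2-acetyl-6-methylhept-5-enoate
Product: 11 methyl 2-bromo-6-methylhept-5-enoate (racemic), via sodium enolate 9 (not isolated), via bromo keto ester 10 (not isolated)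
Conditions: NaH (1.05 equiv), THF, 0 °C; NBS (1.05 equiv), −78 → 0 °C; then NaOMe (0.2 equiv), MeOH, 0 °C; 1 M HCl work-up
Reagents that add atoms: N-bromosuccinimide, O=C1CCC(=O)N1Br
Why: Enolate bromination (the preformed enolate reacts with NBS far faster than the trisubstituted olefin) followed by retro-Claisen deacetylation of the non-enolisable α-bromo β-keto ester by catalytic methoxide, the leaving group being the stabilised α-bromo ester enolate.

**Step 6 (key step)**
Reactants: 5 (S)-4-(diphenylmethyl)-3-[(R)-2-[3-(furan-3-yl)propyl]pent-4-enoyl]oxazolidin-2-one; 11 methyl 2-bromo-6-methylhept-5-enoate (racemic)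
Product: 12 methyl (2R,6S)-6-[(S)-4-(diphenylmethyl)-2-oxooxazolidine-3-carbonyl]-9-(furan-3-yl)-2-(4-methylpent-3-en-1-yl)nonanoate
Conditions: NiBr2·MeOCH2CH2OMe (10 mol %), C2-symmetric 2,2'-(propane-2,2-diyl)bis(4-phenyl-4,5-dihydrooxazole) (12 mol %, enantiomer chosen for the 2R product), (EtO)2MeSiH (2 equiv), KF (2.5 equiv), rac-11 (1.5 equiv), DMA, 0 °C → rt
Reagents that add atoms: none
Why: Proposed new method: a chiral bis(oxazoline) nickel hydride (from NiBr2, silane and KF) adds anti-Markovnikov to the terminal olefin of 5 only (the trisubstituted olefin, furan and imide are inert), while bromine-atom abstraction from rac-11 by monovalent nickel gives a planar α-ester radical so that both enantiomers of 11 converge; capture of this radical by the chiral primary-alkylnickel and reductive elimination forms the C–C bond and sets the (R) ester centre under catalyst control, the existing centre being 1,5-remote. The closest known reaction type is the enantioconvergent nickel hydride hydroalkylation of terminal olefins with racemic α-bromo amides, supported by enantioconvergent nickel-catalysed couplings of racemic α-bromo esters with organosilicon nucleophiles.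

**Step 7**
Reactants: 12 methyl (2R,6S)-6-[(S)-4-(diphenylmethyl)-2-oxooxazolidine-3-carbonyl]-9-(furan-3-yl)-2-(4-methylpent-3-en-1-yl)nonanoate
Product: 14 (2S,6R)-2-[3-(furan-3-yl)propyl]-7-methoxy-6-(4-methylpent-3-en-1-yl)-7-oxoheptanoic acid (target), via peroxy acid 13 (not isolated)
Conditions: LiOH·H2O (2 equiv), 30% H2O2 (4 equiv), THF/H2O 3:1, 0 °C; Na2SO3 (aq), 0 °C; then 0.5 M HCl to pH 3–4
Reagents that add atoms: hydrogen peroxide, OO
Why: Evans hydroperoxide cleavage: LiOOH attacks the exocyclic imide carbonyl much faster than hydroxide hydrolyses the α-branched methyl ester, the percarboxylate is reduced by sulfite before acidification so the furan and olefin are not oxidised, and neither α-centre is enolised at 0 °C.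

**Compound list**
1 | 2-(furan-3-yl)ethan-1-ol | OCCc1ccoc1 | starting material
2 | 3-(2-iodoethyl)furan | ICCc1ccoc1 | intermediate
3 | acryloyl chloride | C=CC(=O)Cl | starting material
4 | (S)-3-acryloyl-4-(diphenylmethyl)oxazolidin-2-one | C=CC(=O)N1[C@@H](C(c2ccccc2)c2ccccc2)COC1=O | intermediate
5 | (S)-4-(diphenylmethyl)-3-[(R)-2-[3-(furan-3-yl)propyl]pent-4-enoyl]oxazolidin-2-one | C=CC[C@@H](CCCc1ccoc1)C(=O)N1[C@@H](C(c2ccccc2)c2ccccc2)COC1=O | intermediate
6 | methyl acetoacetate (methyl 3-oxobutanoate) | COC(=O)CC(C)=O | starting material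
7 | 5-bromo-2-methylpent-2-ene | CC(C)=CCCBr | starting material
8 | methyl 2-acetyl-6-methylhept-5-enoate (racemic) | COC(=O)C(CCC=C(C)C)C(C)=O | intermediate
9 | sodium enolate of 8 (sodium 3-(methoxycarbonyl)-7-methylocta-2,6-dien-2-olate) | COC(=O)C(CCC=C(C)C)=C(C)[O-].[Na+] | intermediate (not isolated)
10 | methyl 2-acetyl-2-bromo-6-methylhept-5-enoate (racemic) | COC(=O)C(Br)(CCC=C(C)C)C(C)=O | intermediate (not isolated)
11 | methyl 2-bromo-6-methylhept-5-enoate (racemic) | COC(=O)C(Br)CCC=C(C)C | intermediate
12 | methyl (2R,6S)-6-[(S)-4-(diphenylmethyl)-2-oxooxazolidine-3-carbonyl]-9-(furan-3-yl)-2-(4-methylpent-3-en-1-yl)nonanoate | COC(=O)[C@@H](CCC=C(C)C)CCC[C@@H](CCCc1ccoc1)C(=O)N1[C@@H](C(c2ccccc2)c2ccccc2)COC1=O | intermediate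
13 | (2S,6R)-2-[3-(furan-3-yl)propyl]-7-methoxy-6-(4-methylpent-3-en-1-yl)-7-oxoheptaneperoxoic acid | COC(=O)[C@@H](CCC=C(C)C)CCC[C@@H](CCCc1ccoc1)C(=O)OO | intermediate (not isolated)
14 | (2S,6R)-2-[3-(furan-3-yl)propyl]-7-methoxy-6-(4-methylpent-3-en-1-yl)-7-oxoheptanoic acid | COC(=O)[C@@H](CCC=C(C)C)CCC[C@@H](CCCc1ccoc1)C(=O)O | target

**Step count**
Total steps: 7. Longest linear sequence: 4 steps (for example 1 → 2 → 5 → 12 → 14; the branches 3 → 4 → 5 and 6/7 → 8 → 11 → 12 are equally long).

**Three steps most likely to fail, each with one fallback**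

Step 6 is the largest risk. A methyl ester is a smaller control element than the anilides for which this coupling is established, so enantioselectivity may be low. Hydrodebromination of 11 and chain walking are further risks, and C2 epimers of 12 would be hard to separate. Fallback: set the centre on an anilide and exchange it for the ester afterwards. Bromo ester 11 is converted with Me2AlN(Me)Ph (from AlMe3 and N-methylaniline, toluene, 0 °C → rt) into racemic 2-bromo-N,6-dimethyl-N-phenylhept-5-enamide F1. F1 is coupled with 5 under the step 6 conditions to give (2R,6S)-6-[(S)-4-(diphenylmethyl)-2-oxooxazolidine-3-carbonyl]-9-(furan-3-yl)-N-methyl-2-(4-methylpent-3-en-1-yl)-N-phenylnonanamide F2. O-Methylation of the anilide with Me3OBF4 (2,6-di-tert-butylpyridine, CH2Cl2, rt; the imide oxygen is much less nucleophilic) gives the methoxyiminium tetrafluoroborate F3. Mild aqueous hydrolysis of F3 (pH 4 buffer) releases N-methylaniline and gives the methyl ester. This fallback sets out from 11 (with 5) and comes back to the route at 12.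

Step 3 is the second risk. The primary radical adds more slowly than the secondary and tertiary radicals usually used, and it can be allylated directly. The electrophilic α-acyl radical may also be trapped by the furan, which is why 2 and the stannane are used in excess and an ethyl-free initiator is chosen. Fallback: separate the radical and the stereodefining events. Reductive radical conjugate addition of 2 to 4 (Bu3SnH by syringe pump, AIBN, benzene, 80 °C) gives (S)-4-(diphenylmethyl)-3-[5-(furan-3-yl)pentanoyl]oxazolidin-2-one F4. Deprotonation with NaN(SiMe3)2 (THF, −78 °C) gives the sodium (Z)-enolate F5, which is alkylated with allyl iodide anti to the CHPh2 group (polar Evans alkylation). This fallback sets out from 2 and 4 and comes back to the route at 5.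

Step 5 is the third risk. NBS may attack the trisubstituted olefin if enolate formation is incomplete, and methoxide may displace the activated secondary bromide. Fallback: leave the acetoacetate route. The lithium enolate of methyl acetate (LiN(i-Pr)2, THF, −78 °C) is alkylated with 7 (DMPU, −78 → −20 °C) to give methyl 6-methylhept-5-enoate F6. F6 is converted (LiN(i-Pr)2, Me3SiCl, −78 °C) into the ketene silyl acetal [(1-methoxy-6-methylhepta-1,5-dien-1-yl)oxy]trimethylsilane F7, which is brominated with NBS at −78 °C. This fallback sets out from 7 and comes back to the route at 11.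

**Further compounds**
F1 | step 6 | racemic 2-bromo-N,6-dimethyl-N-phenylhept-5-enamide | CN(c1ccccc1)C(=O)C(Br)CCC=C(C)C
F2 | step 6 | (2R,6S)-6-[(S)-4-(diphenylmethyl)-2-oxooxazolidine-3-carbonyl]-9-(furan-3-yl)-N-methyl-2-(4-methylpent-3-en-1-yl)-N-phenylnonanamide | CN(c1ccccc1)C(=O)[C@@H](CCC=C(C)C)CCC[C@@H](CCCc1ccoc1)C(=O)N1[C@@H](C(c2ccccc2)c2ccccc2)COC1=O
F3 | step 6 | methoxyiminium tetrafluoroborate from O-methylation of F2 | COC(=[N+](C)c1ccccc1)[C@@H](CCC=C(C)C)CCC[C@@H](CCCc1ccoc1)C(=O)N1[C@@H](C(c2ccccc2)c2ccccc2)COC1=O.F[B-](F)(F)F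
F4 | step 3 | (S)-4-(diphenylmethyl)-3-[5-(furan-3-yl)pentanoyl]oxazolidin-2-one | O=C(CCCCc1ccoc1)N1[C@@H](C(c2ccccc2)c2ccccc2)COC1=O
F5 | step 3 | sodium (Z)-enolate of F4 | [Na+].[O-]/C(=C\CCCc1ccoc1)N1[C@@H](C(c2ccccc2)c2ccccc2)COC1=O
F6 | step 5 | methyl 6-methylhept-5-enoate | COC(=O)CCCC=C(C)C
F7 | step 5 | [(1-methoxy-6-methylhepta-1,5-dien-1-yl)oxy]trimethylsilane | COC(O[Si](C)(C)C)=CCCC=C(C)C
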